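**Retrosynthetic overview**
- The target comes from one LiAlH4 reduction of a trans-dibenzylbutyrolactone carrying a trans-2-aryl-2,3-dihydrobenzofuran-3-carboxylate (lactone to 1,4-diol, ester to CH2OH, aryl pivalates to phenols).
- The dihydrobenzofuran comes from an oxidative ring contraction (1,2-aryl shift, PhI(OAc)2) of a (2S)-flavanone; this is the last ring formed, by contraction of the pyranone ring.
- The flavanone C2–aryl bond (ring C) comes from an asymmetric conjugate addition of an arylboronic acid to a chromone.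
- The chromone–lactone C–C bond comes from a nickel-catalysed reductive conjugate arylation of an (R)-α-methylene-β-benzylbutyrolactone (ring A) with 6-bromo-8-methoxychromone (ring B); this is the new step.
- The lactone comes from Heck arylation and asymmetric hydrogenation of an itaconic half ester; all three arenes come from catechol. Ring order: chromone pyranone, lactone, then contraction of the pyranone to the dihydrofuran.

Assumption: the sense of induction of the two chiral catalysts is assigned by analogy with itaconate hydrogenation and cyclic-enone arylation, is checked on the first run (rotation of the lactone, CD of the flavanone), and the ligand antipode is used if it is opposite.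

Abbreviations: Piv = 2,2-dimethylpropanoyl; ring A = benzyl ring, ring B = benzofuran benzo ring, ring C = 2-aryl ring.

**Route**

Step 1
Reactants: 1 benzene-1,2-diol (catechol)
Product: 2 2-methoxyphenol
Conditions: MeI (0.9 equiv), K2CO3 (1 equiv), acetone, 56 °C
Reagents that add atoms: iodomethane, CI
Why: Williamson mono-O-methylation; sub-stoichiometric MeI limits dimethylation and unreacted catechol is washed out with water.

Step 2
Reactants: 2 2-methoxyphenol
Product: 3 4-bromo-2-methoxyphenol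
Conditions: NBS (1.0 equiv), MeCN, 0 °C
Reagents that add atoms: N-bromosuccinimide, O=C1CCC(=O)N1Br
Why: Electrophilic aromatic bromination goes para to the free OH, the stronger director.

Step 3
Reactants: 3 4-bromo-2-methoxyphenol
Product: 4 4-bromo-2-methoxyphenyl 2,2-dimethylpropanoate
Conditions: PivCl (1.2 equiv), Et3N (1.5 equiv), DMAP (5 mol %), CH2Cl2, 0 to 23 °C
Reagents that add atoms: pivaloyl chloride, CC(C)(C)C(Cl)=O
Why: DMAP-catalysed O-acylation; the pivalate protects the phenol through the oxidative step, makes the ring less electron-rich, and is removed by the final hydride reduction.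

Step 4
Reactants: 4 4-bromo-2-methoxyphenyl 2,2-dimethylpropanoate
Product: 5 [3-methoxy-4-(pivaloyloxy)phenyl]boronic acid
Conditions: B2(OH)4 (2 equiv), Pd(OAc)2 (2 mol %), XPhos (4 mol %), KOAc (3 equiv), EtOH, 80 °C; then 1 M HCl
Reagents that add atoms: tetrahydroxydiboron, OB(O)B(O)O
Why: Palladium-catalysed Miyaura-type borylation of the aryl bromide gives the boronic acid directly under weakly basic conditions that leave the hindered ester intact.

Step 5
Reactants: 3 4-bromo-2-methoxyphenol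
Product: 7 1-(5-bromo-2-hydroxy-3-methoxyphenyl)ethan-1-one, via aryl acetate 6 (not isolated)
Conditions: AcCl (1.2 equiv), TiCl4 (1.5 equiv), 1,2-dichlorobenzene, 120 °C; then 1 M HCl
Reagents that add atoms: acetyl chloride, CC(Cl)=O
Why: O-acetylation followed by TiCl4-mediated Fries rearrangement; the para position is blocked by Br, so the acyl group goes to the only free ortho position of the titanium phenoxide.

Step 6
Reactants: 7 1-(5-bromo-2-hydroxy-3-methoxyphenyl)ethan-1-one
Product: 9 6-bromo-8-methoxy-4H-chromen-4-one, via enaminone 8 (not isolated)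
Conditions: Me2NCH(OMe)2 (1.5 equiv), toluene, 100 °C; then conc. HCl, CH2Cl2, 40 °C
Reagents that add atoms: N,N-dimethylformamide dimethyl acetal, COC(OC)N(C)C
Why: Enaminone condensation, then acid-promoted intramolecular oxa-Michael addition and loss of dimethylamine (chromone synthesis).

Step 7
Reactants: 10 itaconic anhydride; 4 4-bromo-2-methoxyphenyl 2,2-dimethylpropanoate
Product: 12 (2E)-4-methoxy-2-{[3-methoxy-4-(pivaloyloxy)phenyl]methylidene}-4-oxobutanoic acid, via monomethyl itaconate 11 (not isolated)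
Conditions: MeOH, 65 °C, evaporate; then 4, Pd(OAc)2 (3 mol %), P(o-tol)3 (6 mol %), Et3N (3 equiv), MeCN, 90 °C
Reagents that add atoms: methanol, CO
Why: Methanol opens the anhydride at the non-conjugated carbonyl, and a Mizoroki–Heck arylation of the 1,1-disubstituted alkene gives the E-benzylidene half ester.

Step 8
Reactants: 12 (2E)-4-methoxy-2-{[3-methoxy-4-(pivaloyloxy)phenyl]methylidene}-4-oxobutanoic acid
Product: 13 (2R)-4-methoxy-2-{[3-methoxy-4-(pivaloyloxy)phenyl]methyl}-4-oxobutanoic acid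
Conditions: H2 (5 bar), [Rh(cod)2]BF4 (1 mol %), (S,S)-Et-DuPhos (1.1 mol %), MeOH, 25 °C
Reagents that add atoms: none
Why: Rhodium–bisphosphine asymmetric hydrogenation of a β-aryl itaconate half ester; chelation of the alkene and the ester carbonyl to rhodium fixes the face of H2 delivery and sets the R centre.

Step 9
Reactants: 13 (2R)-4-methoxy-2-{[3-methoxy-4-(pivaloyloxy)phenyl]methyl}-4-oxobutanoic acid
Product: 15 (4R)-4-{[3-methoxy-4-(pivaloyloxy)phenyl]methyl}oxolan-2-one, via hydroxy ester 14 (not isolated)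
Conditions: BH3·SMe2 (1.3 equiv), THF, −10 to 23 °C; then H2O; TsOH·H2O (5 mol %), toluene, 60 °C
Reagents that add atoms: none
Why: Borane reduces the carboxylic acid chemoselectively in the presence of both esters, and acid-catalysed lactonisation follows; the stereocentre is not touched.

Step 10
Reactants: 15 (4R)-4-{[3-methoxy-4-(pivaloyloxy)phenyl]methyl}oxolan-2-one
Product: 18 (4R)-4-{[3-methoxy-4-(pivaloyloxy)phenyl]methyl}-3-methylideneoxolan-2-one, via Mannich base 16 (not isolated), via methiodide 17 (not isolated)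
Conditions: LiN(iPr)2 (1.1 equiv), THF, −78 °C; CH2=NMe2+ I− (1.5 equiv), −78 to 23 °C; then MeI (5 equiv), MeOH, 23 °C; then aq. NaHCO3, CH2Cl2, 23 °C
Reagents that add atoms: N,N-dimethylmethyleneiminium iodide, C=[N+](C)C.[I-]
Why: Mannich reaction of the lithium enolate with the iminium salt, N-methylation and base-induced elimination of trimethylamine (α-methylenation); C4 is not enolisable and keeps its configuration.

Step 11
Reactants: 9 6-bromo-8-methoxy-4H-chromen-4-one; 18 (4R)-4-{[3-methoxy-4-(pivaloyloxy)phenyl]methyl}-3-methylideneoxolan-2-one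
Product: 20 (3R,4R)-3-[(8-methoxy-4-oxo-4H-chromen-6-yl)methyl]-4-{[3-methoxy-4-(pivaloyloxy)phenyl]methyl}oxolan-2-one, via cis-lactone 19 (not isolated)
Conditions: 9 (1.5 equiv), NiBr2·3H2O (10 mol %), 2,2′-bipyridine (12 mol %), Zn dust (2 equiv), H2O (2 equiv), DMF/pyridine 9:1, 60 °C; then filter; DBU (1 equiv), toluene, 80 °C
Reagents that add atoms: none
Why: Proposed new method: nickel-catalysed reductive conjugate arylation of a β-substituted α-methylene-γ-butyrolactone by an aryl bromide; zerovalent nickel (from NiBr2 and Zn) inserts into the C–Br bond of 9, the aryl–nickel species adds to the unhindered exocyclic CH2 of 18, and the nickel enolate is protonated by water instead of undergoing β-hydride elimination, so C4 is not scrambled; protonation anti to the C4 benzyl group gives mainly cis 19, which DBU equilibrates through the lactone enolate to the more stable trans (3R,4R) lactone 20; the closest known reaction types are the nickel/zinc reductive conjugate addition of aryl halides to acrylates and enones and the Heck arylation of α-methylene lactones.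

Step 12
Reactants: 20 (3R,4R)-3-[(8-methoxy-4-oxo-4H-chromen-6-yl)methyl]-4-{[3-methoxy-4-(pivaloyloxy)phenyl]methyl}oxolan-2-one; 5 [3-methoxy-4-(pivaloyloxy)phenyl]boronic acid
Product: 21 (3R,4R)-3-{[(2S)-8-methoxy-2-[3-methoxy-4-(pivaloyloxy)phenyl]-4-oxo-3,4-dihydro-2H-chromen-6-yl]methyl}-4-{[3-methoxy-4-(pivaloyloxy)phenyl]methyl}oxolan-2-one
Conditions: 5 (2 equiv), Pd(OCOCF3)2 (5 mol %), (R)-t-BuPyOx (6 mol %), NH4PF6 (30 mol %), H2O (5 equiv), ClCH2CH2Cl, 60 °C
Reagents that add atoms: none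
Why: Asymmetric conjugate addition of an arylboronic acid to a chromone catalysed by divalent palladium with a pyridine–oxazoline ligand; face-selective carbopalladation of C2=C3 sets the 2S centre under catalyst control, and water protonates the palladium enolate.

Step 13
Reactants: 21 (3R,4R)-3-{[(2S)-8-methoxy-2-[3-methoxy-4-(pivaloyloxy)phenyl]-4-oxo-3,4-dihydro-2H-chromen-6-yl]methyl}-4-{[3-methoxy-4-(pivaloyloxy)phenyl]methyl}oxolan-2-one
Product: 24 methyl (2S,3S)-7-methoxy-2-[3-methoxy-4-(pivaloyloxy)phenyl]-5-{[(3R,4R)-4-{[3-methoxy-4-(pivaloyloxy)phenyl]methyl}-2-oxooxolan-3-yl]methyl}-2,3-dihydro-1-benzofuran-3-carboxylate, via enol ether 22 (not isolated), via iodanyl ketal 23 (not isolated)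
Conditions: PhI(OAc)2 (1.3 equiv), H2SO4 (2 equiv), HC(OMe)3, 23 °C
Reagents that add atoms: trimethyl orthoformate, COC(OC)OC
Why: Oxidative ring contraction of a flavanone with a λ3-iodane (1,2-aryl shift): acid and orthoformate give enol ether 22, trivalent iodine adds to C3 anti to the 2-aryl group and methanol adds to C4 (23), then the electron-rich ring B carbon C4a, antiperiplanar to the equatorial C3–I bond, migrates from C4 to C3 as iodobenzene leaves, so the pyranone contracts to the dihydrofuran and the old C4 becomes the methyl ester; C2 is untouched, C3 is formed trans to the aryl group (2S,3S), and the acylated ring C is too electron-poor to compete as migrating group.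

Step 14
Reactants: 24 methyl (2S,3S)-7-methoxy-2-[3-methoxy-4-(pivaloyloxy)phenyl]-5-{[(3R,4R)-4-{[3-methoxy-4-(pivaloyloxy)phenyl]methyl}-2-oxooxolan-3-yl]methyl}-2,3-dihydro-1-benzofuran-3-carboxylate
Product: 25 (2R,3R)-2-{[(2S,3R)-2-(4-hydroxy-3-methoxyphenyl)-3-(hydroxymethyl)-7-methoxy-2,3-dihydro-1-benzofuran-5-yl]methyl}-3-[(4-hydroxy-3-methoxyphenyl)methyl]butane-1,4-diol (CNP0256425.1)
Conditions: LiAlH4 (6 equiv), THF, 0 to 40 °C; aq. potassium sodium tartrate
Reagents that add atoms: none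
Why: Global hydride reduction: the lactone gives the 1,4-diol, the methyl ester gives the CH2OH group and both aryl pivalates are cleaved to phenols; no stereocentre is epimerised, and the C3 descriptor changes from S to R only through the priority change from CO2Me to CH2OH.

**Compound list**

1 | benzene-1,2-diol (catechol) | Oc1ccccc1O | starting material
2 | 2-methoxyphenol | COc1ccccc1O | intermediate
3 | 4-bromo-2-methoxyphenol | COc1cc(Br)ccc1O | intermediate
4 | 4-bromo-2-methoxyphenyl 2,2-dimethylpropanoate | COc1cc(Br)ccc1OC(=O)C(C)(C)C | intermediate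
5 | [3-methoxy-4-(pivaloyloxy)phenyl]boronic acid | COc1cc(B(O)O)ccc1OC(=O)C(C)(C)C | intermediate
6 | 4-bromo-2-methoxyphenyl acetate | COc1cc(Br)ccc1OC(C)=O | intermediate
7 | 1-(5-bromo-2-hydroxy-3-methoxyphenyl)ethan-1-one | CC(=O)c1cc(Br)cc(OC)c1O | intermediate
8 | (2E)-1-(5-bromo-2-hydroxy-3-methoxyphenyl)-3-(dimethylamino)prop-2-en-1-one | CN(C)/C=C/C(=O)c1cc(Br)cc(OC)c1O | intermediate
9 | 6-bromo-8-methoxy-4H-chromen-4-one | O=c1ccoc2c(OC)cc(Br)cc12 | intermediate
10 | itaconic anhydride (3-methylideneoxolane-2,5-dione) | C=C1CC(=O)OC1=O | starting material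
11 | 4-methoxy-2-methylidene-4-oxobutanoic acid (monomethyl itaconate) | C=C(CC(=O)OC)C(=O)O | intermediate
12 | (2E)-4-methoxy-2-{[3-methoxy-4-(pivaloyloxy)phenyl]methylidene}-4-oxobutanoic acid | OC(=O)/C(CC(=O)OC)=C/c1ccc(OC(=O)C(C)(C)C)c(OC)c1 | intermediate
13 | (2R)-4-methoxy-2-{[3-methoxy-4-(pivaloyloxy)phenyl]methyl}-4-oxobutanoic acid | COc1cc(C[C@@H](C(=O)O)CC(=O)OC)ccc1OC(=O)C(C)(C)C | intermediate
14 | methyl (3R)-3-(hydroxymethyl)-4-[3-methoxy-4-(pivaloyloxy)phenyl]butanoate | COc1cc(C[C@@H](CO)CC(=O)OC)ccc1OC(=O)C(C)(C)C | intermediate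
15 | (4R)-4-{[3-methoxy-4-(pivaloyloxy)phenyl]methyl}oxolan-2-one | COc1cc(C[C@H]2COC(=O)C2)ccc1OC(=O)C(C)(C)C | intermediate
16 | (3S,4R)-3-[(dimethylamino)methyl]-4-{[3-methoxy-4-(pivaloyloxy)phenyl]methyl}oxolan-2-one (trans Mannich base) | COc1cc(C[C@H]2COC(=O)[C@@H]2CN(C)C)ccc1OC(=O)C(C)(C)C | intermediate
17 | {[(3S,4R)-4-{[3-methoxy-4-(pivaloyloxy)phenyl]methyl}-2-oxooxolan-3-yl]methyl}trimethylammonium iodide | COc1cc(C[C@H]2COC(=O)[C@@H]2C[N+](C)(C)C)ccc1OC(=O)C(C)(C)C.[I-] | intermediate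
18 | (4R)-4-{[3-methoxy-4-(pivaloyloxy)phenyl]methyl}-3-methylideneoxolan-2-one | COc1cc(C[C@H]2COC(=O)C2=C)ccc1OC(=O)C(C)(C)C | intermediate
19 | (3S,4R)-3-[(8-methoxy-4-oxo-4H-chromen-6-yl)methyl]-4-{[3-methoxy-4-(pivaloyloxy)phenyl]methyl}oxolan-2-one (cis isomer of 20) | O=c1ccoc2c(OC)cc(C[C@@H]3C(=O)OC[C@@H]3Cc3ccc(OC(=O)C(C)(C)C)c(OC)c3)cc12 | intermediate
20 | (3R,4R)-3-[(8-methoxy-4-oxo-4H-chromen-6-yl)methyl]-4-{[3-methoxy-4-(pivaloyloxy)phenyl]methyl}oxolan-2-one (trans) | O=c1ccoc2c(OC)cc(C[C@H]3C(=O)OC[C@@H]3Cc3ccc(OC(=O)C(C)(C)C)c(OC)c3)cc12 | intermediate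
21 | (3R,4R)-3-{[(2S)-8-methoxy-2-[3-methoxy-4-(pivaloyloxy)phenyl]-4-oxo-3,4-dihydro-2H-chromen-6-yl]methyl}-4-{[3-methoxy-4-(pivaloyloxy)phenyl]methyl}oxolan-2-one | O=C1C[C@@H](c3ccc(OC(=O)C(C)(C)C)c(OC)c3)Oc2c(OC)cc(C[C@H]3C(=O)OC[C@@H]3Cc3ccc(OC(=O)C(C)(C)C)c(OC)c3)cc12 | intermediate
22 | (3R,4R)-3-{[(2S)-4,8-dimethoxy-2-[3-methoxy-4-(pivaloyloxy)phenyl]-2H-chromen-6-yl]methyl}-4-{[3-methoxy-4-(pivaloyloxy)phenyl]methyl}oxolan-2-one (methyl enol ether of 21) | COC1=C[C@@H](c3ccc(OC(=O)C(C)(C)C)c(OC)c3)Oc2c(OC)cc(C[C@H]3C(=O)OC[C@@H]3Cc3ccc(OC(=O)C(C)(C)C)c(OC)c3)cc12 | intermediate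
23 | 2,3-trans 3-[acetoxy(phenyl)-λ3-iodanyl] 4,4-dimethyl ketal of 21 (2R,3R by the sequence rule; C2 unchanged in space) | COC1(OC)[C@H](I(OC(C)=O)c4ccccc4)[C@@H](c3ccc(OC(=O)C(C)(C)C)c(OC)c3)Oc2c(OC)cc(C[C@H]3C(=O)OC[C@@H]3Cc3ccc(OC(=O)C(C)(C)C)c(OC)c3)cc12 | intermediate
24 | methyl (2S,3S)-7-methoxy-2-[3-methoxy-4-(pivaloyloxy)phenyl]-5-{[(3R,4R)-4-{[3-methoxy-4-(pivaloyloxy)phenyl]methyl}-2-oxooxolan-3-yl]methyl}-2,3-dihydro-1-benzofuran-3-carboxylate | COC(=O)[C@@H]1[C@@H](c2ccc(OC(=O)C(C)(C)C)c(OC)c2)Oc2c(OC)cc(C[C@H]3C(=O)OC[C@@H]3Cc3ccc(OC(=O)C(C)(C)C)c(OC)c3)cc12 | intermediate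
25 | (2R,3R)-2-{[(2S,3R)-2-(4-hydroxy-3-methoxyphenyl)-3-(hydroxymethyl)-7-methoxy-2,3-dihydro-1-benzofuran-5-yl]methyl}-3-[(4-hydroxy-3-methoxyphenyl)methyl]butane-1,4-diol | COc1cc(C[C@@H](CO)[C@H](CO)Cc2cc(OC)c3c(c2)[C@H](CO)[C@@H](c2ccc(O)c(OC)c2)O3)ccc1O | target

**Step count and risks**

Total steps: 14. Longest linear sequence: 11 steps (1, 2, 3, 7, 8, 9, 10, 11, 12, 13, 14).

The three steps most likely to fail:

Step 11 (the proposed new step). Risks are biaryl homocoupling or hydrodebromination of 9, reduction of the methylene group of 18, and slow cis-to-trans equilibration. The fallback uses known chemistry and sets out from 9. Miyaura borylation (B2pin2, PdCl2(dppf), KOAc, dioxane, 80 °C) gives 8-methoxy-6-(4,4,5,5-tetramethyl-1,3,2-dioxaborolan-2-yl)-4H-chromen-4-one F3. A 1,4-addition of F3 to 18 catalysed by monovalent rhodium ([RhCl(cod)]2, K3PO4, dioxane/H2O, 50 °C), followed by the same DBU equilibration, comes back to the route at 20.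

Step 13 (late-stage ring contraction). Risks are dehydrogenation to the flavone, methoxylation at C3, migration of ring C instead of ring B, and iodination of the electron-rich rings. The fallback replaces the iodane chemistry by a Wolff ring contraction and sets out from 21. Enolisation with LiN(SiMe3)2 at −78 °C and C-acylation with CF3CO2CH2CF3 give the 3-(trifluoroacetyl) derivative of 21 F4. Detrifluoroacetylative diazo transfer (MsN3, Et3N, MeCN) gives the 3-diazo derivative of 21 F5. Photochemical Wolff rearrangement in MeOH (350 nm) gives 24 together with the C3 epimer of 24 F6, and catalytic DBU (CH2Cl2, 23 °C) converts the epimer to the trans ester, so the fallback comes back at 24.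

Step 5 (Fries rearrangement on a bromo-deactivated guaiacol). Risks are low conversion and O-demethylation. The fallback builds the acetyl group in three known operations and sets out from 3. Magnesium-mediated ortho-formylation (MgCl2, Et3N, paraformaldehyde, MeCN, 80 °C) gives 5-bromo-2-hydroxy-3-methoxybenzaldehyde F1. Addition of MeMgBr (2.2 equiv, THF, 0 °C) gives 1-(5-bromo-2-hydroxy-3-methoxyphenyl)ethan-1-ol F2. Benzylic oxidation with MnO2 (CH2Cl2, 23 °C) comes back at 7.

Further compounds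
F1 | step 5 | 5-bromo-2-hydroxy-3-methoxybenzaldehyde | O=Cc1cc(Br)cc(OC)c1O
F2 | step 5 | 1-(5-bromo-2-hydroxy-3-methoxyphenyl)ethan-1-ol (racemic) | CC(O)c1cc(Br)cc(OC)c1O
F3 | step 11 | 8-methoxy-6-(4,4,5,5-tetramethyl-1,3,2-dioxaborolan-2-yl)-4H-chromen-4-one | O=c1ccoc2c(OC)cc(B3OC(C)(C)C(C)(C)O3)cc12
F4 | step 13 | 3-(trifluoroacetyl) derivative of 21 | O=C1C(C(=O)C(F)(F)F)[C@@H](c3ccc(OC(=O)C(C)(C)C)c(OC)c3)Oc2c(OC)cc(C[C@H]3C(=O)OC[C@@H]3Cc3ccc(OC(=O)C(C)(C)C)c(OC)c3)cc12
F5 | step 13 | 3-diazo derivative of 21 | O=C1C(=[N+]=[N-])[C@@H](c3ccc(OC(=O)C(C)(C)C)c(OC)c3)Oc2c(OC)cc(C[C@H]3C(=O)OC[C@@H]3Cc3ccc(OC(=O)C(C)(C)C)c(OC)c3)cc12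
F6 | step 13 | C3 epimer of 24 (cis 2S,3R ester) | COC(=O)[C@H]1[C@@H](c2ccc(OC(=O)C(C)(C)C)c(OC)c2)Oc2c(OC)cc(C[C@H]3C(=O)OC[C@@H]3Cc3ccc(OC(=O)C(C)(C)C)c(OC)c3)cc12
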